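**Plan**

1. Ring B is the central ring (C1 butyryl, C2/C4/C6 OH, C3 and C5 CH2). Ring A is the outer ring whose butyryl lies between OMe and OH, ring C the one whose butyryl lies between two OH.
2. First cut: the three phenol C–O bonds of ring B (C2–O, C4–O, C6–O) go back to C–F. Each lies ortho or para to the ring B C1 carbonyl, which is what lets benzyloxide displace all three fluorides.
3. Second cut: the outer-ring butyryl C–C bonds (ring A C5, ring C C3), then the three C–C bonds of ring B at C1, C3 and C5. These three carbons are the C–H positions of 1,3,5-trifluorobenzene, each between two fluorines and so lithiated in turn.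
4. Forward: methylphloroglucinol is formylated and O-differentiated into the ring A and ring C aldehydes. Trifluorobenzene is joined to the ring A aldehyde, the ring C aldehyde and a butyryl donor in that order, each carbinol being reduced to CH2. Both outer rings are then butyrylated, the fluorides exchanged and the benzyl ethers removed.
5. No ring is built; all three benzene rings are bought. The target has no stereocentre; the carbinol centres formed on the way are racemic and are erased by reduction.

Key step: step 12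

Remark: ring A is taken to be acylated before ring C in step 11, and the fluoride para to the carbonyl to leave first in step 12; another order changes only the unisolated intermediates 20, 23 and 24, not the products.

Abbreviations: ArA = 2,6-bis(benzyloxy)-4-methoxy-3-methylphenyl; ArC = 4,6-bis(benzyloxy)-2-methoxy-3-methylphenyl; ArA′ = 2,6-bis(benzyloxy)-3-butanoyl-4-methoxy-5-methylphenyl; ArC′ = 2,4-bis(benzyloxy)-3-butanoyl-6-methoxy-5-methylphenyl.

**Route**

Step 1
Reactants: 1 2-methylbenzene-1,3,5-triol (methylphloroglucinol)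
Product: 3 2,4,6-trihydroxy-3-methylbenzaldehyde, via iminium chloride 2 (not isolated)
Conditions: POCl3, DMF, EtOAc, 0 °C → rt; then H2O, 60 °C
Reagents that add atoms: N,N-dimethylformamide CN(C)C=O (formyl carbon); water O (formyl oxygen)
Why: Vilsmeier–Haack formylation: the chloroiminium ion attacks one of the two equivalent free ring carbons of the electron-rich triol, so only one aldehyde can form once iminium salt 2 is hydrolysed.

Step 2
Reactants: 3 2,4,6-trihydroxy-3-methylbenzaldehyde
Product: 4 2,6-dihydroxy-4-methoxy-3-methylbenzaldehyde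
Conditions: Me2SO4 (1 equiv), K2CO3 (1 equiv), acetone, 0 °C → rt
Reagents that add atoms: dimethyl sulfate COS(=O)(=O)OC
Why: Selective Williamson O-methylation: the hydroxyl para to the formyl group is the most acidic and is free, whereas the two ortho hydroxyls are hindered and hydrogen-bonded to the carbonyl, so one equivalent of dimethyl sulfate should go to O4.

Step 3
Reactants: 4 2,6-dihydroxy-4-methoxy-3-methylbenzaldehyde
Product: 5 2,6-bis(benzyloxy)-4-methoxy-3-methylbenzaldehyde (ring A aldehyde, ArA–CHO)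
Conditions: BnBr (2.5 equiv), K2CO3, DMF, 60 °C
Reagents that add atoms: benzyl bromide BrCc1ccccc1
Why: Williamson etherification: excess benzyl bromide in warm DMF should alkylate both chelated ortho phenols, and nothing else in 4 can react.

Step 4
Reactants: 3 2,4,6-trihydroxy-3-methylbenzaldehyde
Product: 6 4,6-bis(benzyloxy)-2-hydroxy-3-methylbenzaldehyde
Conditions: BnBr (2 equiv), K2CO3 (2 equiv), acetone, rt
Reagents that add atoms: benzyl bromide BrCc1ccccc1
Why: Regioselective Williamson benzylation: the para hydroxyl reacts first, then the ortho hydroxyl at C6 next to a ring hydrogen, while the one at C2, squeezed between formyl and methyl, should stay behind as the chelated phenol, as in partial alkylation of C-methylated phloroglucinol carbonyl compounds.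

Step 5
Reactants: 6 4,6-bis(benzyloxy)-2-hydroxy-3-methylbenzaldehyde
Product: 7 4,6-bis(benzyloxy)-2-methoxy-3-methylbenzaldehyde (ring C aldehyde, ArC–CHO)
Conditions: MeI (excess), K2CO3, DMF, 50 °C
Reagents that add atoms: iodomethane CI
Why: Williamson methylation of the last, hindered and chelated phenol, which a small electrophile in excess in DMF should still reach.

Step 6
Reactants: 8 1,3,5-trifluorobenzene; 5 ring A aldehyde
Product: 10 racemic (ArA)(2,4,6-trifluorophenyl)methanol, via 2,4,6-trifluorophenyllithium 9 (not isolated)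
Conditions: n-BuLi, THF, −78 °C; then 5, −78 °C; then H2O
Reagents that add atoms: none
Why: Deprotonation between two fluorines followed by 1,2-addition of an aryllithium to an aldehyde: 9 is stable at −78 °C and the non-enolisable aldehyde can only add; the carbinol carbon is racemic and loses its oxygen in step 7.

Step 7
Reactants: 10 racemic (ArA)(2,4,6-trifluorophenyl)methanol
Product: 11 1,3,5-trifluoro-2-(ArA-methyl)benzene
Conditions: Et3SiH, TFA, CH2Cl2, 0 °C
Reagents that add atoms: none
Why: Ionic hydrogenation: TFA ionises the carbinol to a cation stabilised by the three alkoxy groups of ring A and Et3SiH delivers hydride, while aryl benzyl ethers and C–F bonds should tolerate the short exposure to acid at 0 °C.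

Step 8
Reactants: 11 1,3,5-trifluoro-2-(ArA-methyl)benzene; 7 ring C aldehyde
Product: 13 racemic (ArC)[3-(ArA-methyl)-2,4,6-trifluorophenyl]methanol, via ring B aryllithium 12 (not isolated)
Conditions: LiN(iPr)2, THF, −78 °C; then 7, −78 °C; then H2O
Reagents that add atoms: none
Why: Fluorine-directed lithiation then aldehyde addition: the amide base removes one of the two equivalent ring B protons lying between two fluorines, leaves the benzyl ethers, the bridge CH2 and the ring A proton alone, and aryllithium 12 adds to 7; the new carbinol is racemic and is reduced in step 9.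

Step 9
Reactants: 13 racemic (ArC)[3-(ArA-methyl)-2,4,6-trifluorophenyl]methanol
Product: 14 1-(ArA-methyl)-3-(ArC-methyl)-2,4,6-trifluorobenzene
Conditions: Et3SiH, TFA, CH2Cl2, 0 °C
Reagents that add atoms: none
Why: Ionic hydrogenation as in step 7, with ring C stabilising the cation; the bridge already in place is safe because its cleavage would need an unstabilised trifluorobenzyl cation.

Step 10
Reactants: 14 1-(ArA-methyl)-3-(ArC-methyl)-2,4,6-trifluorobenzene; 15 N-methoxy-N-methylbutanamide
Product: 18 1-[3-(ArA-methyl)-5-(ArC-methyl)-2,4,6-trifluorophenyl]butan-1-one, via ring B aryllithium 16 (not isolated), via lithium Weinreb adduct 17 (not isolated)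
Conditions: LiN(iPr)2, THF, −78 °C; then 15, −78 °C; then aq. HCl
Reagents that add atoms: none
Why: Weinreb ketone synthesis: the last ring B proton, again between two fluorines, is removed by the amide base and aryllithium 16 acylates only once because the chelated adduct 17 holds until the acidic quench.

Step 11
Reactants: 18 1-[3-(ArA-methyl)-5-(ArC-methyl)-2,4,6-trifluorophenyl]butan-1-one; 19 butanoic acid
Product: 21 1-[3-(ArA′-methyl)-5-(ArC′-methyl)-2,4,6-trifluorophenyl]butan-1-one, via ring A monoacylated ketone 20 (not isolated)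
Conditions: 19 (6 equiv), TFAA (5 equiv), CH2Cl2, 0 °C → rt
Reagents that add atoms: none
Why: Friedel–Crafts acylation through the mixed anhydride of 19 and TFAA: each outer ring has exactly one free carbon activated by three alkoxy groups, ring B is deactivated by fluorine and carbonyl, no Lewis acid is present to strip benzyl ethers, and the bridges cannot open under acid because ring B is electron-poor.

Step 12
Reactants: 21 1-[3-(ArA′-methyl)-5-(ArC′-methyl)-2,4,6-trifluorophenyl]butan-1-one; 22 benzyl alcohol (source of the benzyloxide, deprotonated in the flask to NaOCH2Ph)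
Product: 25 1-[2,4,6-tris(benzyloxy)-3-(ArA′-methyl)-5-(ArC′-methyl)phenyl]butan-1-one, via 4-benzyloxy-2,6-difluoro ketone 23 (not isolated), via 2,4-bis(benzyloxy)-6-fluoro ketone 24 (not isolated)
Conditions: NaH (8 equiv), 22 (excess, neat), 0 °C → rt until H2 evolution ends; then DMSO (BnOH/DMSO 1:3), 21, 25 → 90 °C, argon
Reagents that add atoms: sodium benzyloxide for the C4 oxygen [Na+].[O-]Cc1ccccc1; sodium benzyloxide for the C2 oxygen [Na+].[O-]Cc1ccccc1; sodium benzyloxide for the C6 oxygen [Na+].[O-]Cc1ccccc1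
Why: Proposed new method: each fluoride of ring B is ortho or para to the C1 butyryl carbonyl, so three equivalents of sodium benzyloxide, made from 22 and NaH, should add at C4, C2 and C6 in turn to give anionic σ-adducts whose charge is delocalised onto the ketone oxygen, and loss of fluoride then forms the three C–O bonds, one benzyloxide being consumed per fluoride; the closest known reaction type is alkoxide displacement of ortho and para fluorides in 2,4-difluoro- and 2,4,6-trifluorophenyl ketones, which has not been carried to exhaustion on a fully substituted ring. No ring closes and no stereocentre forms. Chemoselectivity should be secured by the substrate, since rings A and C carry no leaving group and fluoride is the best leaving group for addition–elimination. Completeness is the demanding point, because every benzyloxy group introduced deactivates ring B and twists the carbonyl further out of conjugation, hence the dipolar aprotic solvent and the stepwise rise in temperature. Free benzyl alcohol is kept in excess so that the ketone is not held as its enolate, which would not stabilise the σ-adduct, all NaH is consumed before DMSO is added, and oxygen is excluded so that no benzaldehyde forms to condense with the three enolisable ketones.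

Step 13
Reactants: 25 1-[2,4,6-tris(benzyloxy)-3-(ArA′-methyl)-5-(ArC′-methyl)phenyl]butan-1-one
Product: 26 1-(3-{[3-butanoyl-2,6-dihydroxy-4-methoxy-5-methylphenyl]methyl}-5-{[3-butanoyl-2,4-dihydroxy-6-methoxy-5-methylphenyl]methyl}-2,4,6-trihydroxyphenyl)butan-1-one (target)
Conditions: H2 (1 atm), Pd/C, EtOAc/MeOH, rt
Reagents that add atoms: none
Why: Catalytic hydrogenolysis of benzyl aryl ethers: all seven benzyl groups leave as toluene, while the two methyl ethers, the diarylmethane bridges and the three hindered ketones, each chelated by the phenols as they appear, should be untouched.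

**Compound list**

1 | 2-methylbenzene-1,3,5-triol | Cc1c(O)cc(O)cc1O | starting material
2 | N-[(2,4,6-trihydroxy-3-methylphenyl)methylidene]-N-methylmethanaminium chloride | C[N+](C)=Cc1c(O)cc(O)c(C)c1O.[Cl-] | intermediate (not isolated)
3 | 2,4,6-trihydroxy-3-methylbenzaldehyde | O=Cc1c(O)cc(O)c(C)c1O | intermediate
4 | 2,6-dihydroxy-4-methoxy-3-methylbenzaldehyde | COc1cc(O)c(C=O)c(O)c1C | intermediate
5 | 2,6-bis(benzyloxy)-4-methoxy-3-methylbenzaldehyde | COc1cc(OCc2ccccc2)c(C=O)c(OCc2ccccc2)c1C | intermediate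
6 | 4,6-bis(benzyloxy)-2-hydroxy-3-methylbenzaldehyde | O=Cc1c(O)c(C)c(OCc2ccccc2)cc1OCc1ccccc1 | intermediate
7 | 4,6-bis(benzyloxy)-2-methoxy-3-methylbenzaldehyde | COc1c(C)c(OCc2ccccc2)cc(OCc2ccccc2)c1C=O | intermediate
8 | 1,3,5-trifluorobenzene | Fc1cc(F)cc(F)c1 | starting material
9 | (2,4,6-trifluorophenyl)lithium | [Li]c1c(F)cc(F)cc1F | intermediate (not isolated)
10 | racemic [2,6-bis(benzyloxy)-4-methoxy-3-methylphenyl](2,4,6-trifluorophenyl)methanol | COc1cc(OCc2ccccc2)c(C(O)c2c(F)cc(F)cc2F)c(OCc2ccccc2)c1C | intermediate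
11 | 1,3-bis(benzyloxy)-5-methoxy-4-methyl-2-[(2,4,6-trifluorophenyl)methyl]benzene | COc1cc(OCc2ccccc2)c(Cc2c(F)cc(F)cc2F)c(OCc2ccccc2)c1C | intermediate
12 | (3-{[2,6-bis(benzyloxy)-4-methoxy-3-methylphenyl]methyl}-2,4,6-trifluorophenyl)lithium | COc1cc(OCc2ccccc2)c(Cc2c(F)c([Li])c(F)cc2F)c(OCc2ccccc2)c1C | intermediate (not isolated)
13 | racemic [4,6-bis(benzyloxy)-2-methoxy-3-methylphenyl](3-{[2,6-bis(benzyloxy)-4-methoxy-3-methylphenyl]methyl}-2,4,6-trifluorophenyl)methanol | COc1cc(OCc2ccccc2)c(Cc2c(F)cc(F)c(C(O)c3c(OC)c(C)c(OCc4ccccc4)cc3OCc3ccccc3)c2F)c(OCc2ccccc2)c1C | intermediate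
14 | 1-{[2,6-bis(benzyloxy)-4-methoxy-3-methylphenyl]methyl}-3-{[4,6-bis(benzyloxy)-2-methoxy-3-methylphenyl]methyl}-2,4,6-trifluorobenzene | COc1cc(OCc2ccccc2)c(Cc2c(F)cc(F)c(Cc3c(OC)c(C)c(OCc4ccccc4)cc3OCc3ccccc3)c2F)c(OCc2ccccc2)c1C | intermediate
15 | N-methoxy-N-methylbutanamide | CCCC(=O)N(C)OC | starting material
16 | (3-{[2,6-bis(benzyloxy)-4-methoxy-3-methylphenyl]methyl}-5-{[4,6-bis(benzyloxy)-2-methoxy-3-methylphenyl]methyl}-2,4,6-trifluorophenyl)lithium | COc1cc(OCc2ccccc2)c(Cc2c(F)c([Li])c(F)c(Cc3c(OC)c(C)c(OCc4ccccc4)cc3OCc3ccccc3)c2F)c(OCc2ccccc2)c1C | intermediate (not isolated)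
17 | racemic lithium 1-[3-(ArA-methyl)-5-(ArC-methyl)-2,4,6-trifluorophenyl]-1-[methoxy(methyl)amino]butan-1-olate | CCCC(O[Li])(N(C)OC)c1c(F)c(Cc2c(OCc3ccccc3)cc(OC)c(C)c2OCc2ccccc2)c(F)c(Cc2c(OC)c(C)c(OCc3ccccc3)cc2OCc2ccccc2)c1F | intermediate (not isolated)
18 | 1-(3-{[2,6-bis(benzyloxy)-4-methoxy-3-methylphenyl]methyl}-5-{[4,6-bis(benzyloxy)-2-methoxy-3-methylphenyl]methyl}-2,4,6-trifluorophenyl)butan-1-one | CCCC(=O)c1c(F)c(Cc2c(OCc3ccccc3)cc(OC)c(C)c2OCc2ccccc2)c(F)c(Cc2c(OC)c(C)c(OCc3ccccc3)cc2OCc2ccccc2)c1F | intermediate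
19 | butanoic acid | CCCC(=O)O | starting material
20 | 1-(3-{[2,6-bis(benzyloxy)-3-butanoyl-4-methoxy-5-methylphenyl]methyl}-5-{[4,6-bis(benzyloxy)-2-methoxy-3-methylphenyl]methyl}-2,4,6-trifluorophenyl)butan-1-one | CCCC(=O)c1c(F)c(Cc2c(OCc3ccccc3)c(C(=O)CCC)c(OC)c(C)c2OCc2ccccc2)c(F)c(Cc2c(OC)c(C)c(OCc3ccccc3)cc2OCc2ccccc2)c1F | intermediate (not isolated)
21 | 1-(3-{[2,6-bis(benzyloxy)-3-butanoyl-4-methoxy-5-methylphenyl]methyl}-5-{[2,4-bis(benzyloxy)-3-butanoyl-6-methoxy-5-methylphenyl]methyl}-2,4,6-trifluorophenyl)butan-1-one | CCCC(=O)c1c(F)c(Cc2c(OCc3ccccc3)c(C(=O)CCC)c(OC)c(C)c2OCc2ccccc2)c(F)c(Cc2c(OC)c(C)c(OCc3ccccc3)c(C(=O)CCC)c2OCc2ccccc2)c1F | intermediate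
22 | benzyl alcohol | OCc1ccccc1 | starting material
23 | 1-[4-(benzyloxy)-3-(ArA′-methyl)-5-(ArC′-methyl)-2,6-difluorophenyl]butan-1-one | CCCC(=O)c1c(F)c(Cc2c(OCc3ccccc3)c(C(=O)CCC)c(OC)c(C)c2OCc2ccccc2)c(OCc2ccccc2)c(Cc2c(OC)c(C)c(OCc3ccccc3)c(C(=O)CCC)c2OCc2ccccc2)c1F | intermediate (not isolated)
24 | 1-[2,4-bis(benzyloxy)-3-(ArA′-methyl)-5-(ArC′-methyl)-6-fluorophenyl]butan-1-one | CCCC(=O)c1c(OCc2ccccc2)c(Cc2c(OCc3ccccc3)c(C(=O)CCC)c(OC)c(C)c2OCc2ccccc2)c(OCc2ccccc2)c(Cc2c(OC)c(C)c(OCc3ccccc3)c(C(=O)CCC)c2OCc2ccccc2)c1F | intermediate (not isolated)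
25 | 1-(2,4,6-tris(benzyloxy)-3-{[2,6-bis(benzyloxy)-3-butanoyl-4-methoxy-5-methylphenyl]methyl}-5-{[2,4-bis(benzyloxy)-3-butanoyl-6-methoxy-5-methylphenyl]methyl}phenyl)butan-1-one | CCCC(=O)c1c(OCc2ccccc2)c(Cc2c(OCc3ccccc3)c(C(=O)CCC)c(OC)c(C)c2OCc2ccccc2)c(OCc2ccccc2)c(Cc2c(OC)c(C)c(OCc3ccccc3)c(C(=O)CCC)c2OCc2ccccc2)c1OCc1ccccc1 | intermediate
26 | 1-(3-{[3-butanoyl-2,6-dihydroxy-4-methoxy-5-methylphenyl]methyl}-5-{[3-butanoyl-2,4-dihydroxy-6-methoxy-5-methylphenyl]methyl}-2,4,6-trihydroxyphenyl)butan-1-one | CCCC(=O)c1c(O)c(Cc2c(O)c(C)c(OC)c(C(=O)CCC)c2O)c(O)c(Cc2c(O)c(C(=O)CCC)c(O)c(C)c2OC)c1O | target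

**Count and risks**

Total steps: 13. Longest linear sequence: 11 steps (1 → 26 through steps 1, 2, 3, 6, 7, 8, 9, 10, 11, 12, 13).

Step 12 (bears the label). The third fluoride exchange may stall on a ring that already carries two benzyloxy groups and a twisted carbonyl, or the ketone may sit as its enolate and switch the activation off. The fallback uses only known reactions, sets out from aldehyde 5 and comes back at 25; the ring B oxygens are bought instead of made. Commercial 1,3,5-tris(benzyloxy)benzene is dibrominated (NBS, 2 equiv, CH2Cl2, 0 °C) to 1,3,5-tris(benzyloxy)-2,4-dibromobenzene F1. One bromine–lithium exchange (n-BuLi, 1 equiv, THF, −78 °C) gives [2,4,6-tris(benzyloxy)-3-bromophenyl]lithium F2, which adds to 5 to give the bromo carbinol [2,4,6-tris(benzyloxy)-3-bromophenyl](ArA)methanol F3. Et3SiH/TFA at low temperature reduces it to the bromo diarylmethane 1,3,5-tris(benzyloxy)-2-(ArA-methyl)-4-bromobenzene F4. A second exchange gives the aryllithium [2,4,6-tris(benzyloxy)-3-(ArA-methyl)phenyl]lithium F5, which adds to 7 to give the carbinol (ArC)[2,4,6-tris(benzyloxy)-3-(ArA-methyl)phenyl]methanol F6. Reduction as before gives 1,3,5-tris(benzyloxy)-2-(ArA-methyl)-4-(ArC-methyl)benzene F7. Its three remaining ring C–H positions, one on each ring, are then butyrylated together with 19 and TFAA, which should give 25 directly. The price is that both bridges now join two electron-rich rings and can be opened by acid, so the reductions and the acylation have to be kept cold and short.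

Step 11. Benzyl ethers may be lost or may migrate in the acidic medium, or the crowded last position of each outer ring may be acylated only sluggishly. The fallback sets out from 18 and comes back at 26; the outer-ring acylation is moved behind the deprotection. 18 is put through the benzyloxide exchange of step 12 to give the heptabenzyl ether without outer butyryl groups, 1-[2,4,6-tris(benzyloxy)-3-(ArA-methyl)-5-(ArC-methyl)phenyl]butan-1-one F8. Hydrogenolysis (H2, Pd/C) gives the heptaphenol 1-(3-{[2,6-dihydroxy-4-methoxy-3-methylphenyl]methyl}-5-{[4,6-dihydroxy-2-methoxy-3-methylphenyl]methyl}-2,4,6-trihydroxyphenyl)butan-1-one F9. A Houben–Hoesch reaction with butanenitrile (ZnCl2, HCl, Et2O, 0 °C) at the single free carbon of each outer phloroglucinol ring gives the bis(ketiminium) dichloride of the target F10, which water at 60 °C hydrolyses to 26.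

Step 4. The two ortho hydroxyls may not be told apart in the second benzylation, so that the regioisomeric dibenzyl ether forms beside 6. The fallback sets out from 3 and comes back at 6; everything is protected and one group is then taken off. 3 is benzylated exhaustively (BnBr, K2CO3, DMF, 60 °C) to 2,4,6-tris(benzyloxy)-3-methylbenzaldehyde F11. MgBr2·OEt2 (toluene/Et2O, reflux) then cleaves, by chelation to the formyl oxygen, the ortho benzyl ether that the neighbouring methyl also pushes out of the ring plane, which should give 6.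

**Further compounds**

F1 | step 12 | 1,3,5-tris(benzyloxy)-2,4-dibromobenzene | Brc1c(OCc2ccccc2)cc(OCc2ccccc2)c(Br)c1OCc1ccccc1
F2 | step 12 | [2,4,6-tris(benzyloxy)-3-bromophenyl]lithium | [Li]c1c(OCc2ccccc2)cc(OCc2ccccc2)c(Br)c1OCc1ccccc1
F3 | step 12 | racemic [2,4,6-tris(benzyloxy)-3-bromophenyl][2,6-bis(benzyloxy)-4-methoxy-3-methylphenyl]methanol | COc1cc(OCc2ccccc2)c(C(O)c2c(OCc3ccccc3)cc(OCc3ccccc3)c(Br)c2OCc2ccccc2)c(OCc2ccccc2)c1C
F4 | step 12 | 1,3,5-tris(benzyloxy)-2-{[2,6-bis(benzyloxy)-4-methoxy-3-methylphenyl]methyl}-4-bromobenzene | COc1cc(OCc2ccccc2)c(Cc2c(OCc3ccccc3)cc(OCc3ccccc3)c(Br)c2OCc2ccccc2)c(OCc2ccccc2)c1C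
F5 | step 12 | (2,4,6-tris(benzyloxy)-3-{[2,6-bis(benzyloxy)-4-methoxy-3-methylphenyl]methyl}phenyl)lithium | COc1cc(OCc2ccccc2)c(Cc2c(OCc3ccccc3)cc(OCc3ccccc3)c([Li])c2OCc2ccccc2)c(OCc2ccccc2)c1C
F6 | step 12 | racemic [4,6-bis(benzyloxy)-2-methoxy-3-methylphenyl](2,4,6-tris(benzyloxy)-3-{[2,6-bis(benzyloxy)-4-methoxy-3-methylphenyl]methyl}phenyl)methanol | COc1cc(OCc2ccccc2)c(Cc2c(OCc3ccccc3)cc(OCc3ccccc3)c(C(O)c3c(OC)c(C)c(OCc4ccccc4)cc3OCc3ccccc3)c2OCc2ccccc2)c(OCc2ccccc2)c1C
F7 | step 12 | 1,3,5-tris(benzyloxy)-2-{[2,6-bis(benzyloxy)-4-methoxy-3-methylphenyl]methyl}-4-{[4,6-bis(benzyloxy)-2-methoxy-3-methylphenyl]methyl}benzene | COc1cc(OCc2ccccc2)c(Cc2c(OCc3ccccc3)cc(OCc3ccccc3)c(Cc3c(OC)c(C)c(OCc4ccccc4)cc3OCc3ccccc3)c2OCc2ccccc2)c(OCc2ccccc2)c1C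
F8 | step 11 | 1-(2,4,6-tris(benzyloxy)-3-{[2,6-bis(benzyloxy)-4-methoxy-3-methylphenyl]methyl}-5-{[4,6-bis(benzyloxy)-2-methoxy-3-methylphenyl]methyl}phenyl)butan-1-one | CCCC(=O)c1c(OCc2ccccc2)c(Cc2c(OCc3ccccc3)cc(OC)c(C)c2OCc2ccccc2)c(OCc2ccccc2)c(Cc2c(OC)c(C)c(OCc3ccccc3)cc2OCc2ccccc2)c1OCc1ccccc1
F9 | step 11 | 1-(3-{[2,6-dihydroxy-4-methoxy-3-methylphenyl]methyl}-5-{[4,6-dihydroxy-2-methoxy-3-methylphenyl]methyl}-2,4,6-trihydroxyphenyl)butan-1-one | CCCC(=O)c1c(O)c(Cc2c(O)cc(OC)c(C)c2O)c(O)c(Cc2c(OC)c(C)c(O)cc2O)c1O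
F10 | step 11 | bis(ketiminium) dichloride of the target (both outer-ring butyryl carbons as C=NH2+) | CCCC(=O)c1c(O)c(Cc2c(O)c(C(=[NH2+])CCC)c(OC)c(C)c2O)c(O)c(Cc2c(OC)c(C)c(O)c(C(=[NH2+])CCC)c2O)c1O.[Cl-].[Cl-]
F11 | step 4 | 2,4,6-tris(benzyloxy)-3-methylbenzaldehyde | O=Cc1c(OCc2ccccc2)cc(OCc2ccccc2)c(C)c1OCc1ccccc1
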